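## Structural features

The target 26 is a trans-fused bicyclo[5.3.0]decane in which seven-membered ring A (C10–C1–C2–C3–C4–C5–C6) shares the C6–C10 bond with five-membered ring B (C6–C7–C8–C9–C10), and the chain C11–C15, an (E,E)-diene with a methyl branch on C11 and a tertiary alcohol at C15, sits on C7. Six stereocentres form one unbroken array C7–C6–C10–C1–C2–C3: the quaternary C10 (methyl β) lies between the C6 methine (H α, trans fusion) and the acetoxy carbon C1 (O α). C1 adjoins the α-oxirane C2–C3 (C3 methyl β), and the C7 chain is α, trans to the C6–C5 bond. Fragile groups are the trisubstituted epoxide next to an ester, the tertiary dienylic alcohol (ionises in acid), the acetate (no carbanion chemistry after it is in place) and the diene geometry. The real difficulty is the quaternary C10 inside a trans five–seven fusion, together with a C1 oxygen that is anti to the C10 methyl group yet syn to the epoxide, so that hydride must reach C1 from the face that carries the methyl group. The key step uses the fact that C7 of ring B carries exactly one exocyclic carbon, C11: if C11 is put back between C7 and C8, ring B becomes the cyclohexanone C6–C7–C11(=O)–C8–C9–C10. The bicycle is then the six–seven homologue of an annulation enedione, in which C10, the C1 carbonyl and the trans C6–C10 fusion are within reach of enamine catalysis and dissolving-metal reduction.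

## Logic of the disconnections

26 ⇒ 25. The acyl C–O bond at C1 is cut first, because the acetate tolerates none of the carbanion or hydride steps. This removes the most labile ester. The forward acylation must take the secondary C1–OH and leave the tertiary C15–OH and the epoxide alone.

25 ⇒ 24. Both C15–CH3 bonds are cut. The tertiary dienylic alcohol would not survive acid or oxidants, so it is unveiled late from an ester that also deactivates the side-chain diene. The forward step is a double methyl addition at low temperature beside a free hydroxyl and an epoxide.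

24 ⇒ 23. The C2–O and C3–O bonds of the oxirane are cut. The epoxide oxygen is cis to the C1 oxygen, which is the outcome of a hydroxyl-directed epoxidation. Two stereocentres fall away. The forward step needs the C1 hydroxyl on the α face and must ignore the side-chain alkenes.

23 ⇒ 22. The C1–H bond is cut, giving an enone and removing one more stereocentre. The forward reduction must be 1,2-selective and deliver hydride to the β face, against the bias of the neighbouring methyl group, so the catalyst has to control it.

22 ⇒ 21 ⇒ 20. The C3–CH3 bond and the C2=C3 π bond are cut: a β-methyl enone is the result of conjugate methyl addition and reoxidation of the trapped enolate. The forward steps must prefer the ring enone to the dienoate. C10 is quaternary, so reoxidation can only go towards C2.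

20 ⇒ 19 ⇒ 18. The C2=C3 π bond is removed and the C1 carbonyl is masked as a dioxolane, because C1 must be protected while the side chain is built with organometallic reagents. Ring A becomes a plain protected cycloheptanone. Dehydrogenation can only go towards C2, and hydrolysis must spare the dienoate.

18 ⇒ 16 + 17. The C11=C12 bond is cut. This is convergent: 17 brings C12–C15 with C13=C14 already E and the ester as C15 precursor. The forward olefination must be E-selective on a hindered methyl ketone.

16 ⇒ 14 (through 15). The C11–CH3 bond is cut, leaving an ester on C7, which is what trapping of a ketene gives. The forward step must stop after one methyl addition.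

14 ⇒ 11 (through 12 and 13). The C7–C8 bond is cut and C8 is rejoined to C11, which reinserts C11 into ring B. Ring B and the C7 stereocentre disappear, and the five–seven bicycle becomes a six–seven annulation product. The forward step needs the 1,2-shift of C8 to beat other carbene pathways, and C7 must settle under thermodynamic control.

11 ⇒ 10 ⇒ 8 (through 9). The C7=N2 unit, the activating acyl group on C7 and the C6–H bond are removed. The diazo group must sit on C7 and not on C8. Only the enolate made by reducing the C6=C7–C11=O enone places the charge on C7, and the same reduction sets C6–H. The forward step must trap this enolate before it equilibrates and must protonate C6 to the trans fusion.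

8 ⇒ 7. The two ketal C–O bonds are cut, which returns the free enedione. The forward ketalisation must choose the saturated C1 carbonyl over the enone carbonyl.

7 ⇒ 4 (through 6). The C6=C7 bond is cut (intramolecular aldol condensation). The bicycle becomes a monocycle and C10 becomes a prochiral centre. Catalyst 5 must distinguish the two enantiotopic ring carbonyls of a seven-membered dione.

4 ⇒ 2 + 3. The C9–C10 bond is cut (conjugate addition of the only acidic carbon of 2 to 3). Two simple fragments result and no selectivity issue arises.

2 ⇒ 1. The C10–CH3 bond is cut (C-alkylation of a cyclic 1,3-dione). Mono-C-alkylation is the only demand.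

## Other disconnections considered

Alternative 1: The cut runs through C1–C10 and C6–C7 at once and takes both rings back to acyclic geranylgeranyl diphosphate A1.
- **Forward key step:** a diphosphate-ionising (class 1) terpene synthase of the daucane type would ionise A1 and bring C2=C3 into the cis geometry that a seven-membered ring demands. It would join C1 to C10 and C6 to C7 and quench the C11 cation by loss of a C12 proton, giving triene A2.
- **In its favour:** rings A and B, the stereocentres C6, C7 and C10 and the (E)-C11=C12 bond would all arise in one operation from an achiral precursor. In skeleton-building economy and in control of this triad the alternative is better than the chosen plan, which needs about nine steps for the same task.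
- **Against it here:** an enzyme with exactly this product specificity must be available or be evolved, and A2 carries no oxygen. C1 would have to be oxidised on the α face although C4 and the C3 methyl group are also allylic. C2=C3 would have to be epoxidised beside two other trisubstituted alkenes. C14=C15 would have to be turned into the C13=C14/C15–OH array (for instance by a photooxygenation ene reaction and reduction) with the same selectivity problem.
- **Comparison:** structurally the alternative forms both rings in one cationic cascade under enzyme control, whereas the chosen plan builds them stepwise and contracts ring B by a 1,2-shift under substrate control. The chosen plan takes each oxygen from a function already in place (C1 from the dione, C15 from the ester) and keeps the diene deactivated as a dienoate while ring A is oxidised. It is the safer design for the late oxidation-state changes and the weaker one in step count to the skeleton.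

Alternative 2: The cut is C1–C10, with C3–C5 reconnected, so that ring A comes from cis-divinylcyclopropane A4. Its cyclopentene half (C6–C10 with the isopropenyl group on C7) would be derived from (R)-limonene A3.
- **Forward key step:** heating A4 should start the [3,3] shift through the boat transition state. The (E)-alkenylboronate terminus C1 bonds to C10, the C3–C5 bond breaks, and cyclohepta-1,4-diene boronate A5 results.
- **In its favour:** C1 and the quaternary C10 would be set together with the relative configuration fixed by the boat geometry. The C3 methyl group and C2=C3 are already present, and oxidation of C1–B with retention would give the α-allylic alcohol for the directed epoxidation. For ring A this is better than the chosen plan, which needs three steps for the C3 methyl/C2=C3 unit and a catalyst-controlled reduction for C1. C7 from the chiral pool is equal in reliability to thermodynamic control at C7.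
- **Against it here:** C10 is a fully substituted cyclopentene carbon whose methyl group points at the cyclopropane methylene in the boat transition state. The rearrangement should therefore be slow and could compete with cyclopropane epimerisation and 1,5-hydrogen shifts. A4 needs a cyclopropanation that is diastereoselective with respect to C7. A5 is an allylic boronate open to 1,3-boron shift. C5=C6 must later be hydrogenated to the trans fusion beside C2=C3 and the isopropenyl group. The isopropenyl group (C12 a terminal methylene) must be extended to the (E,E)-diene without a reaction that defines the C11=C12 geometry.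
- **Comparison:** mechanistically a concerted sigmatropic shift closes ring A here, against a photochemical ring contraction that closes ring B in the chosen plan. The chosen plan is weaker on ring A, stronger on the ring fusion (dissolving-metal reduction) and on the side chain (C11 arrives as a carbonyl and is olefinated directly). Step counts should be similar.

Alternative 3: The cuts are C6–C7 and C9–C10 on a monocyclic ring A, leading back to 2,6-dimethylcyclohepta-2,6-dien-1-one A6, alkenylalane A7 and allyl bromide A8.
- **Forward key step:** CuCl2 with a chiral N-heterocyclic carbene ligand would catalyse the conjugate addition of A7 to C6 of the α-methyl enone arm of A6. The aluminium enolate would be allylated by A8 at C10 anti to the new substituent to give enone A9. Ring B would then close by ring-closing metathesis between the C7 methylidene and the allyl group, forming C7=C8.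
- **In its favour:** both ring-fusion centres arise in one flask under catalyst control. The C1 carbonyl, C2=C3 and the C3 methyl group are present from the start, so the steps the chosen plan spends on them vanish. C11 arrives as a masked methyl ketone, the same C7 acetyl oxidation level that the chosen route reaches in 16. In step economy and in the handling of ring A this alternative is better. It closes ring B at the same C7–C8 bond as the chosen plan, by metathesis instead of a 1,2-shift.
- **Against it here:** enantioselective addition to a seven-membered α-substituted enone followed by alkylation of a hindered aluminium enolate to a quaternary centre is a demanding combination. The C7=C8 alkene would have to be reduced beside the C2=C3 enone.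
- **Comparison:** C7 would again rest on equilibration next to the C11 carbonyl, so on that point the two plans are equal. Structurally the alternative keeps ring A intact and adds ring B, while the chosen plan builds both rings by annulation and then contracts one. The chosen plan uses older, individually well-understood operations at the price of roughly five more steps.

Key step: step 7

Remark on numbering: locants C1–C15 are those of 26 in every name below; α is the face opposite the C10 methyl group, β the face of that methyl group.
Remark on structures: 11 and 14 carry C6 and C10 (14 also C7) in the same absolute configuration as 26.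
Assumption 1: L-proline induces the same sense at C10 in the seven-membered triketone 4 as in the six-membered series (S at C10).
Assumption 2: in the oxazaborolidine reduction of 22 the quaternary C10 acts as the large substituent of the C1 carbonyl.

Step 1
Reactants: 1 cycloheptane-1,3-dione
Product: 2 2-methylcycloheptane-1,3-dione
Conditions: MeI (1.1 equiv), K2CO3 (1.1 equiv), acetone, 56 °C
Reagents that add atoms: iodomethane, CI
Why: C-alkylation of the stabilised enolate of a cyclic 1,3-dione; a slight excess of a small electrophile limits O-alkylation and double alkylation.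

Step 2
Reactants: 2 2-methylcycloheptane-1,3-dione; 3 methyl vinyl ketone
Product: 4 2-methyl-2-(3-oxobutyl)cycloheptane-1,3-dione
Conditions: Et3N (0.1 equiv), EtOAc, 25 °C
Reagents that add atoms: none
Why: Michael addition of the only acidic C–H of 2 (C10) to the enone forms C9–C10; the product is achiral, with C10 prochiral.

Step 3
Reactants: 4 2-methyl-2-(3-oxobutyl)cycloheptane-1,3-dione; 5 L-proline (catalyst)
Product: 7 (S)-10-methylbicyclo[5.4.0]undec-6-ene-1,11-dione (target numbering; six-membered ring C6–C7–C11–C8–C9–C10), via ketol 6 (not isolated)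
Conditions: L-proline (0.5 equiv), DMSO, 25 °C; then p-TsOH·H2O (cat.), toluene, 80 °C
Reagents that add atoms: none
Why: Hajos–Parrish–Eder–Sauer–Wiechert cyclisation: the proline enamine of the side-chain ketone attacks one of the two enantiotopic ring carbonyls in a hydrogen-bonded transition state, which should set C10 as S; acid-catalysed dehydration of the cis ketol 6 then gives C6=C7 with loss of water.

Step 4
Reactants: 7 (S)-10-methylbicyclo[5.4.0]undec-6-ene-1,11-dione
Product: 8 (S)-1,1-ethylenedioxy-10-methylbicyclo[5.4.0]undec-6-en-11-one
Conditions: ethylene glycol (solvent), p-TsOH·H2O (1 equiv), 4 Å MS, 25 °C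
Reagents that add atoms: ethylene glycol, OCCO
Why: Kinetic ketalisation takes the saturated C1 carbonyl, since the enone carbonyl is deactivated by conjugation; room temperature avoids migration of C6=C7.

Step 5
Reactants: 8 (S)-1,1-ethylenedioxy-10-methylbicyclo[5.4.0]undec-6-en-11-one
Product: 10 (6S,10S)-1,1-ethylenedioxy-10-methyl-7-(trifluoroacetyl)-trans-bicyclo[5.4.0]undecan-11-one (C7 epimers and enol form), via lithium enolate 9 (not isolated)
Conditions: Li (2.2 equiv), t-BuOH (1.0 equiv), NH3(l)–THF, −78 °C; isoprene; evaporate NH3; THF, −78 °C, CF3CO2CH2CF3 (2.5 equiv); aq. NH4Cl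
Reagents that add atoms: 2,2,2-trifluoroethyl trifluoroacetate, O=C(OCC(F)(F)F)C(F)(F)F (lithium, [Li], is carried only in 9)
Why: Dissolving-metal reduction protonates C6 axially to the trans fusion (H anti to the C10 methyl group) and leaves the C7=C11 enolate regiodefined (Stork enolate); C-trifluoroacetylation at −78 °C goes through a stable tetrahedral adduct, so proton exchange that would move the charge to C8 is avoided.

Step 6
Reactants: 10 (6S,10S)-1,1-ethylenedioxy-10-methyl-7-(trifluoroacetyl)-trans-bicyclo[5.4.0]undecan-11-one
Product: 11 (6R,10S)-7-diazo-1,1-ethylenedioxy-10-methyl-trans-bicyclo[5.4.0]undecan-11-one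
Conditions: 4-acetamidobenzenesulfonyl azide (1.5 equiv), Et3N (1.5 equiv), H2O (1 equiv), MeCN, 25 °C
Reagents that add atoms: 4-acetamidobenzenesulfonyl azide, CC(=O)Nc1ccc(cc1)S(=O)(=O)N=[N+]=[N-]
Why: Detrifluoroacetylative diazo transfer (Regitz type): the enolate of the activated 1,3-dicarbonyl adds to the azide at C7 and the adduct fragments with loss of the trifluoroacetyl group onto the sulfonamide; C6 is not touched, and the sulfonyl azide chosen is a shock-insensitive one.

Step 7
Reactants: 11 (6R,10S)-7-diazo-1,1-ethylenedioxy-10-methyl-trans-bicyclo[5.4.0]undecan-11-one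
Product: 14 methyl (6S,7R,10S)-1,1-ethylenedioxy-10-methyl-trans-bicyclo[5.3.0]decane-7-carboxylate (ester α; trans to C5), via ketene 12 (not isolated), via C7-epimeric ester 13 (not isolated)
Conditions: hν (medium-pressure Hg lamp, Pyrex, λ > 300 nm), degassed MeOH (0.01 M), 20 °C; then NaOMe (0.3 equiv), MeOH, 50 °C
Reagents that add atoms: methanol, CO
Why: Irradiation excites the diazo ketone, whose C7=N2 and C11=O units are held s-cis by the six-membered ring, so loss of N2 and the 1,2-shift of C8 from C11 to C7 should occur together (photochemical Wolff rearrangement) to give ketene 12. Methanol adds to the ketene carbon C11 and the ester enol is protonated at C7, probably mainly from the open α face, which would give the cis ester 13 beside 14. Sodium methoxide then epimerises C7 through the ester enolate to 14, in which the ester is trans to the C6–C5 bond and away from the C10 methyl group. The closest known reaction type is the photolytic ring contraction of 2-diazocyclohexanones to cyclopentanecarboxylates in methanol, as used for nor-steroids. Ring B is closed by contraction of the six-membered ring through a 1,2-alkyl shift that forms C7–C8, not by an exo or endo cyclisation, so no Baldwin-type constraint applies. C7 is the only new stereocentre and is set by thermodynamic control; C6 and C10 take no part and keep the trans fusion. The step needs migration of C8 to beat the carbene pathways (1,2-hydride shift from C6, O–H insertion into methanol); the locked s-cis geometry, direct irradiation without a triplet sensitiser and the fact that C8 is the only group on C11 able to migrate secure this. The dioxolane is inert to neutral methanol, to light above 300 nm and to methoxide.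

Step 8
Reactants: 14 methyl (6S,7R,10S)-1,1-ethylenedioxy-10-methyl-trans-bicyclo[5.3.0]decane-7-carboxylate
Product: 16 (6S,7R,10S)-7-acetyl-1,1-ethylenedioxy-10-methyl-trans-bicyclo[5.3.0]decane, via Weinreb amide 15 (not isolated)
Conditions: MeNH(OMe)·HCl (1.6 equiv), i-PrMgCl (3.2 equiv), THF, −20 → 0 °C; then MeMgBr (3 equiv), 0 → 25 °C; aq. NH4Cl
Reagents that add atoms: methylmagnesium bromide, C[Mg]Br (N,O-dimethylhydroxylamine hydrochloride, CNOC.Cl, supplies the amide group of 15 only)
Why: Weinreb ketone synthesis in one flask: the chloromagnesium amide MeN(OMe)MgCl converts the ester into 15, whose chelated adduct with MeMgBr does not collapse until work-up, so a single methyl group (the C11 methyl) is added; C7 already has its thermodynamic configuration.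

Step 9
Reactants: 16 (6S,7R,10S)-7-acetyl-1,1-ethylenedioxy-10-methyl-trans-bicyclo[5.3.0]decane; 17 triethyl (E)-4-phosphonocrotonate
Product: 18 ethyl (2E,4E)-5-[(6S,7R,10S)-1,1-ethylenedioxy-10-methyl-trans-bicyclo[5.3.0]decan-7-yl]hexa-2,4-dienoate
Conditions: 17 (2.5 equiv), LiN(SiMe3)2 (2.4 equiv), THF, −78 → 25 °C
Reagents that add atoms: none
Why: Vinylogous Horner–Wadsworth–Emmons olefination forms C11=C12; reversible addition should place the chain trans to the bulky ring substituent on C11 (E), and C13=C14 is E from the reagent.

Step 10
Reactants: 18 ethyl (2E,4E)-5-[(6S,7R,10S)-1,1-ethylenedioxy-10-methyl-trans-bicyclo[5.3.0]decan-7-yl]hexa-2,4-dienoate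
Product: 19 ethyl (2E,4E)-5-[(6S,7R,10S)-10-methyl-1-oxo-trans-bicyclo[5.3.0]decan-7-yl]hexa-2,4-dienoate
Conditions: 1 M HCl, THF, 25 °C
Reagents that add atoms: water, O
Why: Acid hydrolysis of the dioxolane; the dienoate tolerates dilute acid, and C7 is now allylic and not α to a carbonyl, so it cannot epimerise.

Step 11
Reactants: 19 ethyl (2E,4E)-5-[(6S,7R,10S)-10-methyl-1-oxo-trans-bicyclo[5.3.0]decan-7-yl]hexa-2,4-dienoate
Product: 20 ethyl (2E,4E)-5-[(6S,7R,10S)-10-methyl-1-oxo-trans-bicyclo[5.3.0]dec-2-en-7-yl]hexa-2,4-dienoate
Conditions: IBX (stabilised, 1.5 equiv), DMSO–toluene (1:2), 70 °C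
Reagents that add atoms: none
Why: IBX dehydrogenation of a ketone through its enol; C10 is quaternary, so only C2 carries α-hydrogens and only C2=C3 can form; a limited excess at 70 °C should stop at the enone.

Step 12
Reactants: 20 ethyl (2E,4E)-5-[(6S,7R,10S)-10-methyl-1-oxo-trans-bicyclo[5.3.0]dec-2-en-7-yl]hexa-2,4-dienoate
Product: 21 ethyl (2E,4E)-5-[(6S,7R,10S)-3,10-dimethyl-1-(trimethylsilyloxy)-trans-bicyclo[5.3.0]dec-1-en-7-yl]hexa-2,4-dienoate (C3 epimers)
Conditions: Me2CuLi (from CuI + 2 MeLi, 1.5 equiv), Me3SiCl (3 equiv), THF, −78 °C; Et3N, pentane, filtration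
Reagents that add atoms: lithium dimethylcuprate, [Li+].C[Cu-]C; chlorotrimethylsilane, C[Si](C)(C)Cl
Why: Silyl-chloride-accelerated Gilman conjugate addition puts the methyl group on C3 and traps the enolate as the C1=C2 silyl enol ether; at −78 °C the ring enone should react well before the dienoate, whose δ-carbon is fully substituted, and the C3 configuration is irrelevant because the centre is removed in step 13.

Step 13
Reactants: 21 ethyl (2E,4E)-5-[(6S,7R,10S)-3,10-dimethyl-1-(trimethylsilyloxy)-trans-bicyclo[5.3.0]dec-1-en-7-yl]hexa-2,4-dienoate
Product: 22 ethyl (2E,4E)-5-[(6S,7R,10S)-3,10-dimethyl-1-oxo-trans-bicyclo[5.3.0]dec-2-en-7-yl]hexa-2,4-dienoate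
Conditions: Pd(OAc)2 (1.05 equiv), MeCN, 25 °C
Reagents that add atoms: none
Why: Saegusa–Ito oxidation: the divalent palladium enolate formed at C2 loses the C3 hydrogen by β-hydride elimination, which restores C2=C3 with the methyl group in place and leaves zerovalent palladium.

Step 14
Reactants: 22 ethyl (2E,4E)-5-[(6S,7R,10S)-3,10-dimethyl-1-oxo-trans-bicyclo[5.3.0]dec-2-en-7-yl]hexa-2,4-dienoate
Product: 23 ethyl (2E,4E)-5-[(1R,6S,7R,10S)-1-hydroxy-3,10-dimethyl-trans-bicyclo[5.3.0]dec-2-en-7-yl]hexa-2,4-dienoate (C1–OH α)
Conditions: (S)-1-methyl-3,3-diphenyltetrahydro-1H,3H-pyrrolo[1,2-c][1,3,2]oxazaborole ((S)-Me-CBS, 0.2 equiv), catecholborane (2 equiv), toluene, −78 °C; MeOH quench, pH 9 buffer wash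
Reagents that add atoms: none
Why: Corey–Bakshi–Shibata reduction, 1,2-selective for the enone; with C10 as the large and the C2 vinyl carbon as the small substituent the (S)-catalyst should deliver hydride to the β face of C1 and so set the hydroxyl α (1R), overriding the substrate preference for attack anti to the C10 methyl group; catecholborane at −78 °C does not hydroborate the alkenes.

Step 15
Reactants: 23 ethyl (2E,4E)-5-[(1R,6S,7R,10S)-1-hydroxy-3,10-dimethyl-trans-bicyclo[5.3.0]dec-2-en-7-yl]hexa-2,4-dienoate
Product: 24 ethyl (2E,4E)-5-[(1S,2S,3R,6S,7R,10S)-2,3-epoxy-1-hydroxy-3,10-dimethyl-trans-bicyclo[5.3.0]decan-7-yl]hexa-2,4-dienoate (epoxide α)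
Conditions: VO(acac)2 (5 mol%), t-BuOOH (1.5 equiv, decane solution), CH2Cl2, 0 → 25 °C
Reagents that add atoms: tert-butyl hydroperoxide, CC(C)(C)OO
Why: VO(acac)2-catalysed hydroxyl-directed epoxidation: oxygen is delivered within the vanadium-bound alkoxide–alkylperoxide complex to the face of C2=C3 that carries the C1 hydroxyl, which sets C2 and C3 (epoxide α, syn to O1); the electron-poor side-chain alkenes are not allylic alcohols and should not react.

Step 16
Reactants: 24 ethyl (2E,4E)-5-[(1S,2S,3R,6S,7R,10S)-2,3-epoxy-1-hydroxy-3,10-dimethyl-trans-bicyclo[5.3.0]decan-7-yl]hexa-2,4-dienoate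
Product: 25 (3E,5E)-6-[(1S,2S,3R,6S,7R,10S)-2,3-epoxy-1-hydroxy-3,10-dimethyl-trans-bicyclo[5.3.0]decan-7-yl]-2-methylhepta-3,5-dien-2-ol
Conditions: MeLi (4 equiv), THF, −78 → −40 °C; aq. NH4Cl
Reagents that add atoms: methyllithium, [Li]C
Why: Double 1,2-addition of methyllithium to the ester gives the C15 tertiary alcohol; at low temperature the trisubstituted epoxide is not opened, and the cis epoxy alkoxide cannot undergo epoxide migration because backside attack on C2 is geometrically impossible.

Step 17
Reactants: 25 (3E,5E)-6-[(1S,2S,3R,6S,7R,10S)-2,3-epoxy-1-hydroxy-3,10-dimethyl-trans-bicyclo[5.3.0]decan-7-yl]-2-methylhepta-3,5-dien-2-ol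
Product: 26 (1S,2S,3R,6S,7R,10S)-2,3-epoxy-7-[(2E,4E)-6-hydroxy-6-methylhepta-2,4-dien-2-yl]-3,10-dimethyl-trans-bicyclo[5.3.0]decan-1-yl acetate (CNP0265175.2)
Conditions: Ac2O (1.5 equiv), pyridine, DMAP (0.1 equiv), CH2Cl2, 0 → 25 °C
Reagents that add atoms: acetic anhydride, CC(=O)OC(C)=O
Why: Nucleophile-catalysed acylation takes the secondary C1 hydroxyl; the tertiary C15 hydroxyl is far slower under these conditions, and the basic medium leaves epoxide and diene untouched.

## Compound list

1 | cycloheptane-1,3-dione | O=C1CCCCC(=O)C1 | starting material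
2 | 2-methylcycloheptane-1,3-dione | CC1C(=O)CCCCC1=O | intermediate
3 | methyl vinyl ketone (but-3-en-2-one) | CC(=O)C=C | starting material
4 | 2-methyl-2-(3-oxobutyl)cycloheptane-1,3-dione | CC(=O)CCC1(C)C(=O)CCCCC1=O | intermediate
5 | L-proline (catalyst) | OC(=O)[C@@H]1CCCN1 | starting material
6 | (6S,10S)-6-hydroxy-10-methyl-cis-bicyclo[5.4.0]undecane-1,11-dione (ketol, OH and CH3 cis; not isolated) | C[C@]12CCC(=O)C[C@@]1(O)CCCCC2=O | intermediate
7 | (S)-10-methylbicyclo[5.4.0]undec-6-ene-1,11-dione (systematic: (1S)-1-methylbicyclo[5.4.0]undec-7-ene-2,9-dione) | C[C@]12CCC(=O)C=C1CCCCC2=O | intermediate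
8 | (S)-1,1-ethylenedioxy-10-methylbicyclo[5.4.0]undec-6-en-11-one | C[C@]12CCC(=O)C=C1CCCCC23OCCO3 | intermediate
9 | lithium (6S,10S)-1,1-ethylenedioxy-10-methyl-trans-bicyclo[5.4.0]undec-7(11)-en-11-olate (not isolated) | C1=C(O[Li])CC[C@@]2(C)[C@H]1CCCCC23OCCO3 | intermediate
10 | (6S,10S)-1,1-ethylenedioxy-10-methyl-7-(trifluoroacetyl)-trans-bicyclo[5.4.0]undecan-11-one (C7 epimers/enol) | O=C(C1C(=O)CC[C@@]2(C)[C@H]1CCCCC23OCCO3)C(F)(F)F | intermediate
11 | (6R,10S)-7-diazo-1,1-ethylenedioxy-10-methyl-trans-bicyclo[5.4.0]undecan-11-one | [N-]=[N+]=C1C(=O)CC[C@@]2(C)[C@H]1CCCCC23OCCO3 | intermediate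
12 | (6S,10S)-1,1-ethylenedioxy-10-methyl-7-(oxomethylidene)-trans-bicyclo[5.3.0]decane (ketene; not isolated) | O=C=C1CC[C@@]2(C)[C@H]1CCCCC23OCCO3 | intermediate
13 | methyl (6S,7S,10S)-1,1-ethylenedioxy-10-methyl-trans-bicyclo[5.3.0]decane-7-carboxylate (C7 epimer, ester β; not isolated) | COC(=O)[C@H]1CC[C@@]2(C)[C@H]1CCCCC23OCCO3 | intermediate
14 | methyl (6S,7R,10S)-1,1-ethylenedioxy-10-methyl-trans-bicyclo[5.3.0]decane-7-carboxylate | COC(=O)[C@@H]1CC[C@@]2(C)[C@H]1CCCCC23OCCO3 | intermediate
15 | (6S,7R,10S)-1,1-ethylenedioxy-N-methoxy-N,10-dimethyl-trans-bicyclo[5.3.0]decane-7-carboxamide (not isolated) | CON(C)C(=O)[C@@H]1CC[C@@]2(C)[C@H]1CCCCC23OCCO3 | intermediate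
16 | (6S,7R,10S)-7-acetyl-1,1-ethylenedioxy-10-methyl-trans-bicyclo[5.3.0]decane | CC(=O)[C@@H]1CC[C@@]2(C)[C@H]1CCCCC23OCCO3 | intermediate
17 | triethyl (E)-4-phosphonocrotonate (ethyl (E)-4-(diethoxyphosphoryl)but-2-enoate) | CCOC(=O)/C=C/CP(=O)(OCC)OCC | starting material
18 | ethyl (2E,4E)-5-[(6S,7R,10S)-1,1-ethylenedioxy-10-methyl-trans-bicyclo[5.3.0]decan-7-yl]hexa-2,4-dienoate | CCOC(=O)/C=C/C=C(\C)[C@@H]1CC[C@@]2(C)[C@H]1CCCCC23OCCO3 | intermediate
19 | ethyl (2E,4E)-5-[(6S,7R,10S)-10-methyl-1-oxo-trans-bicyclo[5.3.0]decan-7-yl]hexa-2,4-dienoate | CCOC(=O)/C=C/C=C(\C)[C@@H]1CC[C@@]2(C)[C@H]1CCCCC2=O | intermediate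
20 | ethyl (2E,4E)-5-[(6S,7R,10S)-10-methyl-1-oxo-trans-bicyclo[5.3.0]dec-2-en-7-yl]hexa-2,4-dienoate | CCOC(=O)/C=C/C=C(\C)[C@@H]1CC[C@@]2(C)[C@H]1CCC=CC2=O | intermediate
21 | ethyl (2E,4E)-5-[(6S,7R,10S)-3,10-dimethyl-1-(trimethylsilyloxy)-trans-bicyclo[5.3.0]dec-1-en-7-yl]hexa-2,4-dienoate (C3 epimers) | CCOC(=O)/C=C/C=C(\C)[C@@H]1CC[C@@]2(C)[C@H]1CCC(C)C=C2O[Si](C)(C)C | intermediate
22 | ethyl (2E,4E)-5-[(6S,7R,10S)-3,10-dimethyl-1-oxo-trans-bicyclo[5.3.0]dec-2-en-7-yl]hexa-2,4-dienoate | CCOC(=O)/C=C/C=C(\C)[C@@H]1CC[C@@]2(C)[C@H]1CCC(C)=CC2=O | intermediate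
23 | ethyl (2E,4E)-5-[(1R,6S,7R,10S)-1-hydroxy-3,10-dimethyl-trans-bicyclo[5.3.0]dec-2-en-7-yl]hexa-2,4-dienoate | CCOC(=O)/C=C/C=C(\C)[C@@H]1CC[C@@]2(C)[C@H]1CCC(C)=C[C@H]2O | intermediate
24 | ethyl (2E,4E)-5-[(1S,2S,3R,6S,7R,10S)-2,3-epoxy-1-hydroxy-3,10-dimethyl-trans-bicyclo[5.3.0]decan-7-yl]hexa-2,4-dienoate | CCOC(=O)/C=C/C=C(\C)[C@@H]1CC[C@@]2(C)[C@H]1CC[C@@]3(C)O[C@H]3[C@H]2O | intermediate
25 | (3E,5E)-6-[(1S,2S,3R,6S,7R,10S)-2,3-epoxy-1-hydroxy-3,10-dimethyl-trans-bicyclo[5.3.0]decan-7-yl]-2-methylhepta-3,5-dien-2-ol | CC(C)(O)/C=C/C=C(\C)[C@@H]1CC[C@@]2(C)[C@H]1CC[C@@]3(C)O[C@H]3[C@H]2O | intermediate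
26 | (1S,2S,3R,6S,7R,10S)-2,3-epoxy-7-[(2E,4E)-6-hydroxy-6-methylhepta-2,4-dien-2-yl]-3,10-dimethyl-trans-bicyclo[5.3.0]decan-1-yl acetate (CNP0265175.2) | CC(=O)O[C@@H]1[C@@H]2O[C@]2(C)CC[C@H]2[C@H](/C(C)=C/C=C/C(C)(C)O)CC[C@]12C | target

## Step count and least certain steps

Total step count: 17. Longest linear sequence: 17 steps, from 1 to 26; 3 and 17 are bought and enter in steps 2 and 9.

**Step 7 (key step).**
- *What may go wrong:* the photoexcited diazo ketone may leak into carbene chemistry (hydride shift from C6 to give back an enone, insertion into the O–H bond of methanol). Light absorption by coloured side products may stall conversion. Equilibration at C7 may stop short of a useful ratio.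
- *Fallback (from 8, back at 14):* a peroxide-driven ring contraction replaces the carbene. Compound 8 is reduced with Li in NH3 as in step 5 and the enolate is quenched with ethyl formate to give the 7-formyl ketone F1. Treating F1 with 30% aqueous H2O2 in buffered t-BuOH at 40 °C should bring about the known oxidative ring contraction of α-formyl ketones. C8 shifts from C11 to C7 in the peroxide adduct and the formyl carbon leaves as formate, giving the carboxylic acid F2. Methylation of F2 with MeI and K2CO3 in DMF gives the mixture of 13 and 14, and NaOMe in methanol converges it on 14.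

**Step 5.**
- *What may go wrong:* proton exchange between the enolate, unreacted ketone and lithium bases before or during acylation would move the charge to C8 and erode the regiochemistry. Over-reduction of the carbonyl and incomplete trans selectivity in the protonation of C6 are further risks.
- *Fallback (from 8, back at 10):* the enolate is isolated in masked form. Reduction with Li in NH3 and t-BuOH, then quenching with Me3SiCl and Et3N (Stork reductive silylation), gives the trimethylsilyl enol ether F3, which can be purified and checked. MeLi in THF at 0 °C then regenerates 9 free of amide and alkoxide, and acylation as in step 5 gives 10.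

**Step 9.**
- *What may go wrong:* addition of the phosphonate anion to the hindered, enolisable methyl ketone may be slow. Geometric control at C11=C12 may be incomplete, giving a mixture of alkene isomers.
- *Fallback (from 14, back at 18):* the C11 methyl group and the alkene geometry are set by syn carbometalation. i-Bu2AlH in toluene at −78 °C reduces 14 to the aldehyde F4. Dimethyl (1-diazo-2-oxopropyl)phosphonate with K2CO3 in MeOH converts F4 into the alkyne F5. Me3Al with Cp2ZrCl2 in CH2Cl2 at 0 °C, where the dioxolane should survive, then I2, gives the (E)-alkenyl iodide F6. A Heck reaction of F6 with ethyl acrylate (Pd(OAc)2, K2CO3, Bu4NCl, DMF) gives 18 with retention at C11=C12.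

**Step 14.**
- *What may go wrong:* the catalyst has to override the intrinsic preference for hydride attack anti to the C10 methyl group, and the assignment of large and small substituent is not certain. Facial selectivity may therefore be poor or reversed.
- *Fallback (from 22, back at 23):* substrate control followed by inversion. NaBH4 with CeCl3·7H2O in MeOH at −78 °C should give mainly the C1 β-alcohol F7. Mitsunobu reaction of F7 with 4-nitrobenzoic acid, Ph3P and diisopropyl azodicarboxylate inverts C1 to the α-4-nitrobenzoate F8. K2CO3 in ethanol then releases 23.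

**Step 3.**
- *What may go wrong:* cyclisation of the seven-membered dione may be slow and the enantioselectivity lower than in the six-membered series.
- *Fallback (from 4, back at 7):* resolution replaces asymmetric catalysis. Compound 4 is cyclised with pyrrolidine and acetic acid to racemic material. Preparative chromatography on a chiral stationary phase separates 7 from its enantiomer F9, which is discarded.

## Further compounds

F1 | step 7 | (6S,10S)-1,1-ethylenedioxy-7-formyl-10-methyl-trans-bicyclo[5.4.0]undecan-11-one (C7 epimers/hydroxymethylene form) | O=CC1C(=O)CC[C@@]2(C)[C@H]1CCCCC23OCCO3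
F2 | step 7 | (6S,10S)-1,1-ethylenedioxy-10-methyl-trans-bicyclo[5.3.0]decane-7-carboxylic acid (C7 epimers) | OC(=O)C1CC[C@@]2(C)[C@H]1CCCCC23OCCO3
F3 | step 5 | (6S,10S)-1,1-ethylenedioxy-10-methyl-11-(trimethylsilyloxy)-trans-bicyclo[5.4.0]undec-7(11)-ene | C1=C(O[Si](C)(C)C)CC[C@@]2(C)[C@H]1CCCCC23OCCO3
F4 | step 9 | (6S,7R,10S)-1,1-ethylenedioxy-10-methyl-trans-bicyclo[5.3.0]decane-7-carbaldehyde | O=C[C@@H]1CC[C@@]2(C)[C@H]1CCCCC23OCCO3
F5 | step 9 | (6S,7R,10S)-1,1-ethylenedioxy-7-ethynyl-10-methyl-trans-bicyclo[5.3.0]decane | C#C[C@@H]1CC[C@@]2(C)[C@H]1CCCCC23OCCO3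
F6 | step 9 | (6S,7R,10S)-1,1-ethylenedioxy-7-[(E)-1-iodoprop-1-en-2-yl]-10-methyl-trans-bicyclo[5.3.0]decane | I/C=C(\C)[C@@H]1CC[C@@]2(C)[C@H]1CCCCC23OCCO3
F7 | step 14 | ethyl (2E,4E)-5-[(1S,6S,7R,10S)-1-hydroxy-3,10-dimethyl-trans-bicyclo[5.3.0]dec-2-en-7-yl]hexa-2,4-dienoate (C1–OH β) | CCOC(=O)/C=C/C=C(\C)[C@@H]1CC[C@@]2(C)[C@H]1CCC(C)=C[C@@H]2O
F8 | step 14 | ethyl (2E,4E)-5-[(1R,6S,7R,10S)-3,10-dimethyl-1-(4-nitrobenzoyloxy)-trans-bicyclo[5.3.0]dec-2-en-7-yl]hexa-2,4-dienoate | CCOC(=O)/C=C/C=C(\C)[C@@H]1CC[C@@]2(C)[C@H]1CCC(C)=C[C@H]2OC(=O)c3ccc(cc3)[N+](=O)[O-]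
F9 | step 3 | (R)-10-methylbicyclo[5.4.0]undec-6-ene-1,11-dione (enantiomer of 7) | C[C@@]12CCC(=O)C=C1CCCCC2=O
A1 | alternative 1 | (2E,6E,10E)-geranylgeranyl diphosphate | CC(C)=CCC/C(C)=C/CC/C(C)=C/CC/C(C)=C/COP(O)(=O)OP(O)(O)=O
A2 | alternative 1 | bicyclic triene hydrocarbon with C2=C3, (E)-C11=C12 and C14=C15 | C1C=C(C)CC[C@H]2[C@H](/C(C)=C/CC=C(C)C)CC[C@]12C
A3 | alternative 2 | (R)-limonene | CC1=CC[C@@H](CC1)C(C)=C
A4 | alternative 2 | cis-divinylcyclopropane: pinacol (E)-2-{1-methyl-2-[2-methyl-5-(prop-1-en-2-yl)cyclopent-1-en-1-yl]cyclopropyl}ethenylboronate | CC1(C)OB(OC1(C)C)/C=C/[C@@]1(C)C[C@H]1C2=C(C)CC[C@H]2C(C)=C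
A5 | alternative 2 | C1 pinacol boronate of the bicyclo[5.3.0]deca-2,5-diene (C3 and C10 methyls, isopropenyl on C7) | CC1(C)OB(OC1(C)C)[C@@H]2C=C(C)CC=C3[C@H](C(C)=C)CC[C@]23C
A6 | alternative 3 | 2,6-dimethylcyclohepta-2,6-dien-1-one | CC1=CCCC(C)=CC1=O
A7 | alternative 3 | diisobutyl[1-(2-methyl-1,3-dioxolan-2-yl)ethenyl]aluminium | CC1(OCCO1)C(=C)[Al](CC(C)C)CC(C)C
A8 | alternative 3 | allyl bromide (3-bromoprop-1-ene) | C=CCBr
A9 | alternative 3 | trans-7-allyl-3,7-dimethyl-6-[1-(2-methyl-1,3-dioxolan-2-yl)ethenyl]cyclohept-2-en-1-one | O=C1C=C(C)CC[C@@H](C(=C)C2(C)OCCO2)[C@]1(C)CC=C
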